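The route rests on cutting ring B at the bond between the spiro carbon and the CH2 group next to CHBr. The precursor of that step is a flat, orcinol-derived aryl silyl ether whose open chain already carries the C(Me)Cl–CHBr pair, set by catalytic enantioselective bromochlorination of a (Z)-allylic alcohol. Fluoride-triggered para C-alkylation of the phenoxide closes ring B, creates the spiro quaternary stereocentre and dearomatises the arene into ring A in one operation. It exploits that the spiro carbon of ring A lies para to the CH= carbon and between the exo-methylene and gem-dimethyl carbons, and that CHBr sits 1,3 to it in ring B, so a chair transition state relays configuration.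

Key step: step 8

Remark: the enantiomer of the chiral Schiff-base ligand in step 6 is taken to be the one that delivers the (2S,3S) bromochloride; its mirror image would be used if the sense of induction on the (Z)-alkene proved opposite.

Step 1
Reactants: 1 2,4-dihydroxy-6-methylbenzaldehyde
Product: 2 2-hydroxy-6-methyl-4-(triisopropylsilyloxy)benzaldehyde
Conditions: i-Pr3SiCl (1.05 equiv), imidazole, CH2Cl2, 0 °C
Reagents that add atoms: triisopropylsilyl chloride, CC(C)[Si](Cl)(C(C)C)C(C)C
Why: Silyl ether formation should be selective for the 4-hydroxyl because the 2-hydroxyl is tied up in a hydrogen bond to the aldehyde and is flanked by it.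

Step 2
Reactants: 2 2-hydroxy-6-methyl-4-(triisopropylsilyloxy)benzaldehyde
Product: 3 2-methoxy-6-methyl-4-(triisopropylsilyloxy)benzaldehyde
Conditions: MeOH, PPh3, DIAD, THF, 0 °C to rt
Reagents that add atoms: methanol, CO
Why: Mitsunobu etherification methylates the remaining chelated phenol under neutral conditions, which spares the base-labile aryl silyl ether para to the aldehyde.

Step 3
Reactants: 3 2-methoxy-6-methyl-4-(triisopropylsilyloxy)benzaldehyde
Product: 4 (4-ethenyl-3-methoxy-5-methylphenoxy)triisopropylsilane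
Conditions: Ph3PCH3Br, NaN(SiMe3)2, THF, 0 °C to rt
Reagents that add atoms: methyltriphenylphosphonium bromide, C[P+](c1ccccc1)(c1ccccc1)c1ccccc1.[Br-]
Why: Wittig methylenation of the hindered but non-enolisable aldehyde should give the styrene cleanly.

Step 4
Reactants: 5 but-2-yn-1-ol
Product: 7 (Z)-3-iodobut-2-en-1-ol, via vinylalanate 6 (not isolated)
Conditions: NaAlH2(OCH2CH2OMe)2 (Red-Al), THF, 0 °C to rt; EtOAc; then I2, THF, −78 °C
Reagents that add atoms: sodium bis(2-methoxyethoxy)aluminium dihydride, [Na+].COCCO[AlH2-]OCCOC; iodine, II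
Why: Alkoxide-directed trans-hydroalumination places aluminium on C3 within a five-membered alanate and iodinolysis with retention gives the (Z)-iodoalkene (hydroalumination–iodination).

Step 5
Reactants: 4 (4-ethenyl-3-methoxy-5-methylphenoxy)triisopropylsilane; 7 (Z)-3-iodobut-2-en-1-ol
Product: 9 (2Z)-5-[2-methoxy-6-methyl-4-(triisopropylsilyloxy)phenyl]-3-methylpent-2-en-1-ol, via B-alkyl-9-BBN adduct 8 (not isolated)
Conditions: 9-BBN, THF, rt; then 7, PdCl2(dppf) (5 mol%), AsPh3, K3PO4 (aq), DMF, rt
Reagents that add atoms: 9-borabicyclo[3.3.1]nonane, C1CCC2CCCC1B2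
Why: Anti-Markovnikov hydroboration of the styrene followed by B-alkyl Suzuki–Miyaura coupling joins the two fragments with retention of the (Z) geometry, the vinyl iodide reacting at room temperature.

Step 6
Reactants: 9 (2Z)-5-[2-methoxy-6-methyl-4-(triisopropylsilyloxy)phenyl]-3-methylpent-2-en-1-ol
Product: 10 (2S,3S)-2-bromo-3-chloro-5-[2-methoxy-6-methyl-4-(triisopropylsilyloxy)phenyl]-3-methylpentan-1-ol
Conditions: NBS, ClTi(OiPr)3, chiral tridentate Schiff-base ligand (salicylaldimine of a chiral amino alcohol, 20 mol%), hexanes, −20 °C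
Reagents that add atoms: N-bromosuccinimide, O=C1CCC(=O)N1Br; chlorotitanium triisopropoxide, CC(C)O[Ti](Cl)(OC(C)C)OC(C)C
Why: In this titanium-mediated catalytic enantioselective bromochlorination of an allylic alcohol the titanium alkoxide of 9 receives bromine at C2 from NBS and chloride at the tertiary C3 from titanium in an anti sense, so the (Z) alkene should give the (2S,3S) pair with the absolute sense fixed by the ligand, while the bulky silyloxy group flanks both free ring positions and should suppress ring bromination.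

Step 7
Reactants: 10 (2S,3S)-2-bromo-3-chloro-5-[2-methoxy-6-methyl-4-(triisopropylsilyloxy)phenyl]-3-methylpentan-1-ol
Product: 11 (2S,3S)-2-bromo-3-chloro-5-[2-methoxy-6-methyl-4-(triisopropylsilyloxy)phenyl]-3-methylpentyl trifluoromethanesulfonate
Conditions: Tf2O, 2,6-lutidine, CH2Cl2, −78 °C; used crude
Reagents that add atoms: trifluoromethanesulfonic anhydride, O=S(=O)(OS(=O)(=O)C(F)(F)F)C(F)(F)F
Why: Sulfonylation of the primary alcohol with triflic anhydride and a hindered base gives a leaving group reactive enough for ring closure at low temperature.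

Step 8
Reactants: 11 (2S,3S)-2-bromo-3-chloro-5-[2-methoxy-6-methyl-4-(triisopropylsilyloxy)phenyl]-3-methylpentyl trifluoromethanesulfonate
Product: 13 (6R,8S,9S)-8-bromo-9-chloro-1-methoxy-5,9-dimethylspiro[5.5]undeca-1,4-dien-3-one, via tetrabutylammonium phenoxide 12 (not isolated)
Conditions: Bu4NF (1.0 equiv, slow addition), THF (5 mM), −78 to 0 °C
Reagents that add atoms: tetrabutylammonium fluoride, CCCC[N+](CCCC)(CCCC)CCCC.[F-]
Why: Fluoride cleaves the Si–O bond and unmasks a naked tetrabutylammonium phenoxide whose para carbon, further activated by the ortho methoxy group, displaces the primary triflate in an intramolecular SN2 reaction; this is an Ar1-6 phenoxide C-alkylation (alkylative dearomatisation) and it turns the flat arene into the cross-conjugated cyclohexadienone of ring A. Ring B closes in the 6-exo-tet mode. The new spiro stereocentre is controlled by the CHBr stereocentre through a chair transition state: bromine sits equatorial and the methoxy-bearing ring carbon, whose oxygen is the only substituent small enough to point over ring B between the two syn-axial hydrogens, takes the axial site, so that this carbon and bromine end up 1,3-trans as in the target. The epimeric spiro centre would need either an axial bromine 1,3-syn to that inward oxygen or the aryl methyl group thrust over ring B. The step needs C-alkylation at the substituted para carbon instead of elimination of triflic acid, attack of fluoride on the triflate or intermolecular O-alkylation; the phenoxide oxygen cannot reach the triflate within the molecule, and low temperature, high dilution and slow addition of one equivalent of fluoride should secure the rest.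

Step 9
Reactants: 13 (6R,8S,9S)-8-bromo-9-chloro-1-methoxy-5,9-dimethylspiro[5.5]undeca-1,4-dien-3-one
Product: 15 (6R,8S,9S)-4,8-dibromo-9-chloro-1-methoxy-5,5,9-trimethylspiro[5.5]undec-1-en-3-one (C4 epimers), via silyl enol ether 14 (not isolated)
Conditions: Me2CuLi, Me3SiCl, THF, −78 to −40 °C; Et3N, pentane, filtration; then NBS, THF, −78 °C
Reagents that add atoms: lithium dimethylcuprate, [Li+].C[Cu-]C; chlorotrimethylsilane, C[Si](C)(C)Cl; N-bromosuccinimide, O=C1CCC(=O)N1Br
Why: Gilman conjugate addition should occur only at the methyl-bearing enone arm (the methoxy enone arm is a vinylogous ester and the locked diequatorial bromochloride cannot reach the antiperiplanar geometry needed for reductive elimination), the silyl enol ether fixes the enolate regiochemistry, and NBS then brominates it alpha to the ketone, the new CHBr centre being of no consequence because it becomes sp2 in step 11.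

Step 10
Reactants: 15 (6R,8S,9S)-4,8-dibromo-9-chloro-1-methoxy-5,5,9-trimethylspiro[5.5]undec-1-en-3-one
Product: 17 (6R,8S,9S)-4,8-dibromo-9-chloro-5,5,9-trimethylspiro[5.5]undec-2-en-1-one (C4 epimers), via allylic alcohol 16 (not isolated)
Conditions: (i-Bu)2AlH, CH2Cl2, −78 °C; then 1 M HCl, THF, 0 °C
Reagents that add atoms: water, O
Why: In this Stork–Danheiser transposition, 1,2-reduction of the vinylogous ester carbonyl and acid hydrolysis of the resulting allylic enol ether move the carbonyl to the carbon next to the spiro centre and delete the oxygen at the former phenol carbon.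

Step 11
Reactants: 17 (6R,8S,9S)-4,8-dibromo-9-chloro-5,5,9-trimethylspiro[5.5]undec-2-en-1-one
Product: 19 (6R,8S,9S)-4,8-dibromo-9-chloro-5,5,9-trimethylspiro[5.5]undec-3-en-1-one, via potassium dienolate 18 (not isolated)
Conditions: KN(SiMe3)2, THF, −78 °C; then inverse quench into AcOH, THF, −78 °C
Reagents that add atoms: potassium bis(trimethylsilyl)amide, [K+].C[Si](C)(C)[N-][Si](C)(C)C
Why: In this deconjugation of the enone the only acidic hydrogen is the gamma CHBr hydrogen, and kinetic protonation of the dienolate at the alpha carbon should give the beta,gamma-unsaturated ketone with the vinyl bromide in place.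

Step 12
Reactants: 19 (6R,8S,9S)-4,8-dibromo-9-chloro-5,5,9-trimethylspiro[5.5]undec-3-en-1-one
Product: 20 (6S,8S,9S)-4,8-dibromo-9-chloro-5,5,9-trimethyl-1-methylidenespiro[5.5]undec-3-ene
Conditions: Cp2Ti(μ-Cl)(μ-CH2)AlMe2 (Tebbe reagent), pyridine, THF–toluene, −40 to 0 °C
Reagents that add atoms: Cp2Ti(μ-Cl)(μ-CH2)AlMe2 (Tebbe reagent), C[Al-]1(C)C[Ti](C2C=CC=C2)(C2C=CC=C2)[Cl+]1
Why: Tebbe methylenation is non-basic and tolerates hindered, easily enolised ketones, so the exocyclic methylene should form without reconjugation.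

Step 13
Reactants: 20 (6S,8S,9S)-4,8-dibromo-9-chloro-5,5,9-trimethyl-1-methylidenespiro[5.5]undec-3-ene
Product: 22 (6S,8S,9S)-4,8-dibromo-9-chloro-5,5,9-trimethyl-1-methylidenespiro[5.5]undec-3-en-2-one, via epimeric allylic alcohols 21 (not isolated)
Conditions: SeO2 (cat.), t-BuOOH, CH2Cl2, 0 °C to rt; then Dess–Martin periodinane, NaHCO3, CH2Cl2, 0 °C
Reagents that add atoms: selenium dioxide, O=[Se]=O; tert-butyl hydroperoxide, CC(C)(C)OO
Why: In this Riley oxidation the ene reaction of SeO2 at the exocyclic methylene and the [2,3]-shift deliver oxygen to the only allylic position (the doubly allylic CH2) with the methylene retained, and Dess–Martin oxidation of the crude epimeric alcohols erases the uncontrolled carbinol centre.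

Step 14
Reactants: 22 (6S,8S,9S)-4,8-dibromo-9-chloro-5,5,9-trimethyl-1-methylidenespiro[5.5]undec-3-en-2-one
Product: 23 (2R,6S,8S,9S)-4,8-dibromo-9-chloro-5,5,9-trimethyl-1-methylidenespiro[5.5]undec-3-en-2-ol
Conditions: (S)-2-methyl-CBS-oxazaborolidine (0.3 equiv), catecholborane, toluene, −78 °C
Reagents that add atoms: none
Why: Corey–Bakshi–Shibata reduction delivers hydride 1,2 under catalyst control, with the carbon bearing the exocyclic methylene and the quaternary spiro neighbour acting as the large group, and should set the (R) carbinol that the nearly mirror-symmetric surroundings of ring A cannot differentiate.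

Compound list
1 | 2,4-dihydroxy-6-methylbenzaldehyde | Cc1cc(O)cc(O)c1C=O | starting material
2 | 2-hydroxy-6-methyl-4-(triisopropylsilyloxy)benzaldehyde | Cc1cc(O[Si](C(C)C)(C(C)C)C(C)C)cc(O)c1C=O | intermediate
3 | 2-methoxy-6-methyl-4-(triisopropylsilyloxy)benzaldehyde | Cc1cc(O[Si](C(C)C)(C(C)C)C(C)C)cc(OC)c1C=O | intermediate
4 | (4-ethenyl-3-methoxy-5-methylphenoxy)triisopropylsilane | C=Cc1c(C)cc(O[Si](C(C)C)(C(C)C)C(C)C)cc1OC | intermediate
5 | but-2-yn-1-ol | CC#CCO | starting material
6 | sodium 2,2-bis(2-methoxyethoxy)-3-methyl-2,5-dihydro-1,2-oxaaluminol-2-uide (cyclic vinylalanate) | CC1=CCO[Al-]1(OCCOC)OCCOC.[Na+] | intermediate (not isolated)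
7 | (Z)-3-iodobut-2-en-1-ol | C/C(I)=C/CO | intermediate
8 | 9-{2-[2-methoxy-6-methyl-4-(triisopropylsilyloxy)phenyl]ethyl}-9-borabicyclo[3.3.1]nonane | Cc1cc(O[Si](C(C)C)(C(C)C)C(C)C)cc(OC)c1CCB1C2CCCC1CCC2 | intermediate (not isolated)
9 | (2Z)-5-[2-methoxy-6-methyl-4-(triisopropylsilyloxy)phenyl]-3-methylpent-2-en-1-ol | C/C(CCc1c(C)cc(O[Si](C(C)C)(C(C)C)C(C)C)cc1OC)=C/CO | intermediate
10 | (2S,3S)-2-bromo-3-chloro-5-[2-methoxy-6-methyl-4-(triisopropylsilyloxy)phenyl]-3-methylpentan-1-ol | Cc1cc(O[Si](C(C)C)(C(C)C)C(C)C)cc(OC)c1CC[C@](C)(Cl)[C@@H](Br)CO | intermediate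
11 | (2S,3S)-2-bromo-3-chloro-5-[2-methoxy-6-methyl-4-(triisopropylsilyloxy)phenyl]-3-methylpentyl trifluoromethanesulfonate | Cc1cc(O[Si](C(C)C)(C(C)C)C(C)C)cc(OC)c1CC[C@](C)(Cl)[C@@H](Br)COS(=O)(=O)C(F)(F)F | intermediate
12 | tetrabutylammonium 4-[(3S,4S)-4-bromo-3-chloro-3-methyl-5-(trifluoromethylsulfonyloxy)pentyl]-3-methoxy-5-methylphenoxide | Cc1cc([O-])cc(OC)c1CC[C@](C)(Cl)[C@@H](Br)COS(=O)(=O)C(F)(F)F.CCCC[N+](CCCC)(CCCC)CCCC | intermediate (not isolated)
13 | (6R,8S,9S)-8-bromo-9-chloro-1-methoxy-5,9-dimethylspiro[5.5]undeca-1,4-dien-3-one | COC1=CC(=O)C=C(C)[C@]12CC[C@](C)(Cl)[C@@H](Br)C2 | intermediate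
14 | (6R,8S,9S)-8-bromo-9-chloro-1-methoxy-5,5,9-trimethyl-3-(trimethylsilyloxy)spiro[5.5]undeca-1,3-diene | COC1=CC(O[Si](C)(C)C)=CC(C)(C)[C@]12CC[C@](C)(Cl)[C@@H](Br)C2 | intermediate (not isolated)
15 | (6R,8S,9S)-4,8-dibromo-9-chloro-1-methoxy-5,5,9-trimethylspiro[5.5]undec-1-en-3-one, both C4 epimers | COC1=CC(=O)C(Br)C(C)(C)[C@]12CC[C@](C)(Cl)[C@@H](Br)C2 | intermediate
16 | (6R,8S,9S)-4,8-dibromo-9-chloro-1-methoxy-5,5,9-trimethylspiro[5.5]undec-1-en-3-ol, epimers at C3 and C4 | COC1=CC(O)C(Br)C(C)(C)[C@]12CC[C@](C)(Cl)[C@@H](Br)C2 | intermediate (not isolated)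
17 | (6R,8S,9S)-4,8-dibromo-9-chloro-5,5,9-trimethylspiro[5.5]undec-2-en-1-one, both C4 epimers | O=C1C=CC(Br)C(C)(C)[C@]12CC[C@](C)(Cl)[C@@H](Br)C2 | intermediate
18 | potassium (6R,8S,9S)-4,8-dibromo-9-chloro-5,5,9-trimethylspiro[5.5]undeca-1,3-dien-1-olate | [K+].[O-]C1=CC=C(Br)C(C)(C)[C@]12CC[C@](C)(Cl)[C@@H](Br)C2 | intermediate (not isolated)
19 | (6R,8S,9S)-4,8-dibromo-9-chloro-5,5,9-trimethylspiro[5.5]undec-3-en-1-one | O=C1CC=C(Br)C(C)(C)[C@]12CC[C@](C)(Cl)[C@@H](Br)C2 | intermediate
20 | (6S,8S,9S)-4,8-dibromo-9-chloro-5,5,9-trimethyl-1-methylidenespiro[5.5]undec-3-ene | C=C1CC=C(Br)C(C)(C)[C@]12CC[C@](C)(Cl)[C@@H](Br)C2 | intermediate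
21 | (6S,8S,9S)-4,8-dibromo-9-chloro-5,5,9-trimethyl-1-methylidenespiro[5.5]undec-3-en-2-ol, both C2 epimers | C=C1C(O)C=C(Br)C(C)(C)[C@]12CC[C@](C)(Cl)[C@@H](Br)C2 | intermediate (not isolated)
22 | (6S,8S,9S)-4,8-dibromo-9-chloro-5,5,9-trimethyl-1-methylidenespiro[5.5]undec-3-en-2-one | C=C1C(=O)C=C(Br)C(C)(C)[C@]12CC[C@](C)(Cl)[C@@H](Br)C2 | intermediate
23 | (2R,6S,8S,9S)-4,8-dibromo-9-chloro-5,5,9-trimethyl-1-methylidenespiro[5.5]undec-3-en-2-ol | C=C1[C@H](O)C=C(Br)C(C)(C)[C@]12CC[C@](C)(Cl)[C@@H](Br)C2 | target

Total step count: 14. Longest linear sequence: 13 steps (steps 1–3 and 5–14); step 4 is the side branch.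

Steps most likely to fail

Step 8 (key step). The ring closure is sterically retarded, because the electrophilic carbon is beta-branched and carries a beta-bromine and the nucleophilic carbon has two ortho substituents. Elimination of triflic acid, displacement of the triflate by fluoride or bromonium-assisted ionisation may therefore outrun it. The fallback sets out from 9 and comes back at 13; it forms the same bond before the halogens are in place. Alcohol 9 would be converted with methyl chloroformate and pyridine into the allylic methyl carbonate F1, and Bu4NF would free the phenol carbonate F2. Zerovalent palladium, as Pd2(dba)3 with the trans-DACH-phenyl bisphosphine ligand (its enantiomer chosen for the 6R product), would ionise the carbonate, and the phenol para carbon would attack the CH2 terminus of the allyl complex (intramolecular asymmetric allylic dearomatisation). This should give (6R)-1-methoxy-5,9-dimethylspiro[5.5]undeca-1,4,8-trien-3-one F3, with the spiro centre now set by the ligand. Anti, Markovnikov bromochlorination of the ring B alkene with Bu4N[BrCl2] would then lead to 13. In this order the face of halogen addition has to be secured by the spiro centre alone, and this is why it is the fallback and not the route.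

Step 9. Conjugate addition at the neopentyl beta-carbon may be sluggish, and electron transfer from the cuprate to the C–Br bonds or attack on the vinylogous ester may then compete. The fallback sets out from 13 and comes back at 15; it brings the carbon in as a small, reversible ylide instead of an organocopper reagent. Corey–Chaykovsky cyclopropanation with dimethylsulfoxonium methylide (Me3S(O)I, NaH, DMSO) should give the cyclopropyl ketone F4. Ring opening with SmI2 (THF, t-BuOH, −78 °C) cleaves the external cyclopropane bond that overlaps with the ketyl and should leave the second methyl group on the quaternary carbon, giving the gem-dimethyl vinylogous ester F5. Enolisation toward its only alpha-CH2 (LiN(SiMe3)2, THF, −78 °C) and bromination with NBS would then give 15.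

Step 6. Enantio- or regiocontrol of halogen delivery to the (Z)-trisubstituted alkene may erode, and the electron-rich ring may be brominated in competition. The fallback sets out from 9 and comes back at 10; it replaces asymmetric catalysis by resolution. NBS and ClTi(OiPr)3 without the chiral ligand should give the racemic anti-bromochloride F6 with the same regiochemistry. Lipase-catalysed acylation (Pseudomonas cepacia lipase, vinyl acetate) would convert the (2R,3R)-alcohol into the acetate F7 and leave (2S,3S)-10 to be recovered; if the enzyme prefers the other enantiomer, the acetate of the wanted one is cleaved enzymatically instead.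

Further compounds
F1 | step 8 | (2Z)-5-[2-methoxy-6-methyl-4-(triisopropylsilyloxy)phenyl]-3-methylpent-2-en-1-yl methyl carbonate | C/C(CCc1c(C)cc(O[Si](C(C)C)(C(C)C)C(C)C)cc1OC)=C/COC(=O)OC
F2 | step 8 | (2Z)-5-(4-hydroxy-2-methoxy-6-methylphenyl)-3-methylpent-2-en-1-yl methyl carbonate | C/C(CCc1c(C)cc(O)cc1OC)=C/COC(=O)OC
F3 | step 8 | (6R)-1-methoxy-5,9-dimethylspiro[5.5]undeca-1,4,8-trien-3-one | COC1=CC(=O)C=C(C)[C@]12CCC(C)=CC2
F4 | step 9 | cyclopropyl ketone: 13 with a CH2 bridge across C4 and C5 of ring A (cyclopropane epimers) | COC1=CC(=O)C2CC2(C)[C@]13CC[C@](C)(Cl)[C@@H](Br)C3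
F5 | step 9 | (6R,8S,9S)-8-bromo-9-chloro-1-methoxy-5,5,9-trimethylspiro[5.5]undec-1-en-3-one | COC1=CC(=O)CC(C)(C)[C@]12CC[C@](C)(Cl)[C@@H](Br)C2
F6 | step 6 | racemic (2S*,3S*)-2-bromo-3-chloro-5-[2-methoxy-6-methyl-4-(triisopropylsilyloxy)phenyl]-3-methylpentan-1-ol | Cc1cc(O[Si](C(C)C)(C(C)C)C(C)C)cc(OC)c1CC[C@](C)(Cl)[C@@H](Br)CO.Cc1cc(O[Si](C(C)C)(C(C)C)C(C)C)cc(OC)c1CC[C@@](C)(Cl)[C@H](Br)CO
F7 | step 6 | (2R,3R)-2-bromo-3-chloro-5-[2-methoxy-6-methyl-4-(triisopropylsilyloxy)phenyl]-3-methylpentyl acetate | Cc1cc(O[Si](C(C)C)(C(C)C)C(C)C)cc(OC)c1CC[C@@](C)(Cl)[C@H](Br)COC(C)=O
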